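**Retrosynthetic overview**
- Target ⇒ Wittig disconnection at C7'=C8': an (S)-6,7-epoxygeranyl tributylphosphonium salt (C10) plus (6R)-8'-apo-ε-caroten-8'-al (C30).
- C30 aldehyde ⇒ C3 and C2 Wittig homologations of (6R)-12'-apo-ε-caroten-12'-al (C25) ⇒ Wittig at C11=C12 between the C15 phosphonium salt from (R)-α-ionone and the C10 dialdehyde.
- Epoxygeranyl unit ⇒ key C4'–C5' C(sp3)–C(sp2) bond made at a cathode: nickel-electrocatalytic coupling of a C6 epoxy iodide with the (E)-enol triflate of methyl acetoacetate.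
- Epoxy iodide ⇒ (R)-α-hydroxy-γ-butyrolactone: tosylate, double MeMgBr addition, oxirane closure with inversion (gives 2'S).
- Ring order: the cyclohexene ring is bought with (R)-α-ionone (6R); the oxirane is the only ring made (step 2), before any C–C coupling.

Assumption: (R)-(+)-α-ionone (enantiopure natural grade) and (R)-(+)-α-hydroxy-γ-butyrolactone are bought as catalogue items, and the target is the all-E (6R,2'S) isomer drawn in the SMILES.

**Route**

Step 1
Reactants: 1 (3R)-3-hydroxydihydrofuran-2(3H)-one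
Product: 2 (3R)-2-oxotetrahydrofuran-3-yl 4-methylbenzenesulfonate
Conditions: TsCl, pyridine, CH2Cl2, 0 °C
Reagents that add atoms: 4-toluenesulfonyl chloride, Cc1ccc(cc1)S(Cl)(=O)=O
Why: O-sulfonylation of the secondary alcohol breaks no bond at the stereocentre, so the (R) centre is kept and turned into a leaving group.

Step 2
Reactants: 2 (3R)-2-oxotetrahydrofuran-3-yl 4-methylbenzenesulfonate
Product: 4 2-[(2S)-3,3-dimethyloxiran-2-yl]ethan-1-ol, via tosyloxy diol 3 (not isolated)
Conditions: MeMgBr (2.3 equiv), THF, −78 → 0 °C; then MeOH, K2CO3, 23 °C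
Reagents that add atoms: methylmagnesium bromide, C[Mg]Br
Why: Double Grignard addition to the lactone carbonyl gives the tertiary alkoxide next to the tosylate, and intramolecular Williamson (3-exo-tet SN2) closure inverts that carbon, converting (R) into the (2'S) oxirane.

Step 3
Reactants: 4 2-[(2S)-3,3-dimethyloxiran-2-yl]ethan-1-ol
Product: 5 (3S)-3-(2-iodoethyl)-2,2-dimethyloxirane
Conditions: PPh3, I2, imidazole, CH2Cl2, 0 °C, dark
Reagents that add atoms: iodine, II
Why: Appel-type iodination replaces the primary hydroxyl by SN2 under imidazole-buffered conditions that leave the trisubstituted oxirane and its stereocentre untouched.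

Step 4
Reactants: 6 methyl acetoacetate
Product: 7 methyl (2E)-3-{[(trifluoromethyl)sulfonyl]oxy}but-2-enoate
Conditions: Tf2O, 25% aq Me4NOH, hexanes, 5 °C
Reagents that add atoms: trifluoromethanesulfonic anhydride, O=S(=O)(OS(=O)(=O)C(F)(F)F)C(F)(F)F
Why: O-triflation of the non-chelated tetramethylammonium enolate of the β-keto ester gives the (E)-enol triflate selectively (a chelating Li+ counter-ion would give Z), a known stereoselective enol triflate synthesis.

Step 5
Reactants: 5 (3S)-3-(2-iodoethyl)-2,2-dimethyloxirane (1.5 equiv), 7 methyl (2E)-3-{[(trifluoromethyl)sulfonyl]oxy}but-2-enoate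
Product: 8 methyl (2E)-5-[(2S)-3,3-dimethyloxiran-2-yl]-3-methylpent-2-enoate
Conditions: NiBr2·dme (10 mol %), 4,4'-di-tert-butyl-2,2'-bipyridine (12 mol %), nBu4NI, nBu4NPF6, DMA, 23 °C; divided cell, carbon-foam cathode, Zn anode in the second chamber, 4 mA cm−2, 2.5 F mol−1
Reagents that add atoms: none
Why: Proposed new method: cathodically generated zerovalent (bipyridine)nickel inserts with retention into the C(sp2)–OTf bond of 7, the alkenylnickel is reduced to monovalent nickel and abstracts iodine from 5, and the primary radical (two carbons from the oxirane, so it does not ring-open) is captured to give an alkyl(alkenyl) trivalent nickel species whose reductive elimination forms the C4'–C5' bond with the E geometry intact; the divided cell keeps Lewis-acidic Zn salts away from the oxirane; the closest known reaction types are the nickel-catalysed cross-electrophile coupling of alkyl halides with vinyl bromides or triflates driven by Zn or Mn powder and the nickel-electrocatalytic decarboxylative alkenylation of redox-active esters with vinyl iodides, whereas the cathodic coupling of an acyclic β-keto-ester (E)-enol triflate with an epoxide-bearing unactivated alkyl iodide has not been shown.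

Step 6
Reactants: 8 methyl (2E)-5-[(2S)-3,3-dimethyloxiran-2-yl]-3-methylpent-2-enoate
Product: 9 (2E)-5-[(2S)-3,3-dimethyloxiran-2-yl]-3-methylpent-2-en-1-ol
Conditions: iBu2AlH (2.3 equiv), CH2Cl2, −78 °C; aq KNaC4H4O6
Reagents that add atoms: none
Why: 1,2-Reduction of the enoate by the aluminium hydride at −78 °C is much faster than hydride opening of the hindered oxirane, and the 2E alkene is not affected.

Step 7
Reactants: 9 (2E)-5-[(2S)-3,3-dimethyloxiran-2-yl]-3-methylpent-2-en-1-ol
Product: 12 tributyl{(2E)-5-[(2S)-3,3-dimethyloxiran-2-yl]-3-methylpent-2-en-1-yl}phosphonium bromide, via allylic mesylate 10 (not isolated), via allylic bromide 11 (not isolated)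
Conditions: MsCl, Et3N, THF, −40 °C; LiBr, 0 °C; then PBu3, 23 °C
Reagents that add atoms: tributylphosphine, CCCCP(CCCC)CCCC; lithium bromide, [Li+].[Br-]
Why: Mesylation, SN2 displacement by bromide and quaternisation of the phosphine all take place at the primary allylic carbon without acid or SN2′ transposition, the standard way to make epoxy-allylic bromides, so the oxirane and the E alkene survive.

Step 8
Reactants: 13 (R)-α-ionone, (3E)-4-[(1R)-2,6,6-trimethylcyclohex-2-en-1-yl]but-3-en-2-one
Product: 14 (1E)-3-methyl-1-[(1R)-2,6,6-trimethylcyclohex-2-en-1-yl]penta-1,4-dien-3-ol (both C3 epimers)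
Conditions: CH2=CHMgBr, THF, −20 → 0 °C; then H2O
Reagents that add atoms: vinylmagnesium bromide, C=C[Mg]Br
Why: Grignard 1,2-addition to the enone carbonyl; the new carbinol centre forms as both epimers but is destroyed in step 9, and the ring stereocentre is not touched.

Step 9
Reactants: 14 (1E)-3-methyl-1-[(1R)-2,6,6-trimethylcyclohex-2-en-1-yl]penta-1,4-dien-3-ol
Product: 15 {(2E,4E)-3-methyl-5-[(1R)-2,6,6-trimethylcyclohex-2-en-1-yl]penta-2,4-dien-1-yl}triphenylphosphonium bromide
Conditions: PPh3·HBr, MeOH, 23 °C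
Reagents that add atoms: triphenylphosphine hydrobromide, [Br-].[PH+](c1ccccc1)(c1ccccc1)c1ccccc1
Why: Acid ionisation of the tertiary bis-allylic alcohol and SN1′ capture of the pentadienyl cation by PPh3 at its terminus (the classical vinyl-ionol to C15 Wittig salt conversion) gives the conjugated salt, mainly 2E, and the ring stereocentre lies outside the cation.

Step 10
Reactants: 15 {(2E,4E)-3-methyl-5-[(1R)-2,6,6-trimethylcyclohex-2-en-1-yl]penta-2,4-dien-1-yl}triphenylphosphonium bromide, 16 (2E,4E,6E)-2,7-dimethylocta-2,4,6-trienedial (1.5 equiv)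
Product: 18 (6R)-12'-apo-ε-caroten-12'-al, via C15 ylide 17 (not isolated)
Conditions: NaOMe, MeOH–CH2Cl2, 0 → 23 °C; then n-heptane, 90 °C
Reagents that add atoms: none
Why: Wittig olefination stops after one aldehyde group because the C25 polyenal is far less electrophilic than the dialdehyde used in excess, and heating converts the hindered 11Z isomer into the all-E aldehyde.

Step 11
Reactants: 18 (6R)-12'-apo-ε-caroten-12'-al, 19 (1,3-dioxolan-2-ylmethyl)triphenylphosphonium bromide
Product: 22 (6R)-10'-apo-ε-caroten-10'-al, via dioxolanylmethylene ylide 20 (not isolated), via C27 dienyl dioxolane 21 (not isolated)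
Conditions: KOtBu, THF, 0 → 23 °C; then 1 M aq HCl, THF, 23 °C
Reagents that add atoms: water, O
Why: Wittig reaction with the acetal-bearing ylide followed by acetal hydrolysis is a two-carbon homologation to the enal that cannot over-homologate, and the acid step equilibrates the new double bond to E.

Step 12
Reactants: 22 (6R)-10'-apo-ε-caroten-10'-al, 23 2-(triphenylphosphoranylidene)propanal
Product: 24 (6R)-8'-apo-ε-caroten-8'-al
Conditions: toluene, 90 °C
Reagents that add atoms: none
Why: Wittig olefination with the stabilised α-methyl formyl ylide is E-selective and stops after one addition because the α-branched product enal is less reactive than the unbranched starting enal.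

Step 13
Reactants: 12 tributyl{(2E)-5-[(2S)-3,3-dimethyloxiran-2-yl]-3-methylpent-2-en-1-yl}phosphonium bromide, 24 (6R)-8'-apo-ε-caroten-8'-al
Product: 26 (6R,2'S)-1',2'-epoxy-1',2'-dihydro-ε,ψ-carotene, via C10 ylide 25 (not isolated)
Conditions: KOtBu (0.95 equiv), THF, −78 °C; then 24, −78 → 0 °C, dark; crystallisation
Reagents that add atoms: none
Why: Wittig olefination with an allylic tributylphosphonium ylide, a class known to give E dienes selectively, forms C7'=C8' under aprotic conditions with no free base left over, so the oxirane, the doubly allylic ring stereocentre and the polyene are preserved; the minor 7'Z isomer is removed by crystallisation.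

**Compound list**

1 | (3R)-3-hydroxydihydrofuran-2(3H)-one, (R)-α-hydroxy-γ-butyrolactone | O=C1OCC[C@H]1O | starting material
2 | (3R)-2-oxotetrahydrofuran-3-yl 4-methylbenzenesulfonate | O=C1OCC[C@H]1OS(=O)(=O)c1ccc(C)cc1 | intermediate
3 | (3R)-1,4-dihydroxy-4-methylpentan-3-yl 4-methylbenzenesulfonate | OCC[C@H](C(C)(C)O)OS(=O)(=O)c1ccc(C)cc1 | intermediate (not isolated)
4 | 2-[(2S)-3,3-dimethyloxiran-2-yl]ethan-1-ol | OCC[C@@H]1OC1(C)C | intermediate
5 | (3S)-3-(2-iodoethyl)-2,2-dimethyloxirane | ICC[C@@H]1OC1(C)C | intermediate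
6 | methyl acetoacetate (methyl 3-oxobutanoate) | COC(=O)CC(C)=O | starting material
7 | methyl (2E)-3-{[(trifluoromethyl)sulfonyl]oxy}but-2-enoate | COC(=O)/C=C(\C)OS(=O)(=O)C(F)(F)F | intermediate
8 | methyl (2E)-5-[(2S)-3,3-dimethyloxiran-2-yl]-3-methylpent-2-enoate | COC(=O)/C=C(\C)CC[C@@H]1OC1(C)C | intermediate
9 | (2E)-5-[(2S)-3,3-dimethyloxiran-2-yl]-3-methylpent-2-en-1-ol, (S)-6,7-epoxygeraniol | OC/C=C(\C)CC[C@@H]1OC1(C)C | intermediate
10 | (2E)-5-[(2S)-3,3-dimethyloxiran-2-yl]-3-methylpent-2-en-1-yl methanesulfonate | CS(=O)(=O)OC/C=C(\C)CC[C@@H]1OC1(C)C | intermediate (not isolated)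
11 | (3S)-3-[(3E)-5-bromo-3-methylpent-3-en-1-yl]-2,2-dimethyloxirane | BrC/C=C(\C)CC[C@@H]1OC1(C)C | intermediate (not isolated)
12 | tributyl{(2E)-5-[(2S)-3,3-dimethyloxiran-2-yl]-3-methylpent-2-en-1-yl}phosphonium bromide | CCCC[P+](CCCC)(CCCC)C/C=C(\C)CC[C@@H]1OC1(C)C.[Br-] | intermediate
13 | (R)-α-ionone, (3E)-4-[(1R)-2,6,6-trimethylcyclohex-2-en-1-yl]but-3-en-2-one | CC1=CCCC(C)(C)[C@H]1/C=C/C(C)=O | starting material
14 | (1E)-3-methyl-1-[(1R)-2,6,6-trimethylcyclohex-2-en-1-yl]penta-1,4-dien-3-ol, both C3 epimers | CC1=CCCC(C)(C)[C@H]1/C=C/C(C)(O)C=C | intermediate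
15 | {(2E,4E)-3-methyl-5-[(1R)-2,6,6-trimethylcyclohex-2-en-1-yl]penta-2,4-dien-1-yl}triphenylphosphonium bromide | CC1=CCCC(C)(C)[C@H]1/C=C/C(C)=C/C[P+](c1ccccc1)(c1ccccc1)c1ccccc1.[Br-] | intermediate
16 | (2E,4E,6E)-2,7-dimethylocta-2,4,6-trienedial | O=C/C(C)=C/C=C/C=C(C)/C=O | starting material
17 | triphenyl{(2E,4E)-3-methyl-5-[(1R)-2,6,6-trimethylcyclohex-2-en-1-yl]penta-2,4-dien-1-ylidene}-λ5-phosphane | CC1=CCCC(C)(C)[C@H]1/C=C/C(C)=C/C=P(c1ccccc1)(c1ccccc1)c1ccccc1 | intermediate (not isolated)
18 | (6R)-12'-apo-ε-caroten-12'-al, (2E,4E,6E,8E,10E,12E)-2,7,11-trimethyl-13-[(1R)-2,6,6-trimethylcyclohex-2-en-1-yl]trideca-2,4,6,8,10,12-hexaenal | CC1=CCCC(C)(C)[C@H]1/C=C/C(C)=C/C=C/C(C)=C/C=C/C=C(C)/C=O | intermediate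
19 | (1,3-dioxolan-2-ylmethyl)triphenylphosphonium bromide | [Br-].C1COC(C[P+](c2ccccc2)(c2ccccc2)c2ccccc2)O1 | starting material
20 | (1,3-dioxolan-2-ylmethylidene)triphenyl-λ5-phosphane | C1COC(C=P(c2ccccc2)(c2ccccc2)c2ccccc2)O1 | intermediate (not isolated)
21 | 2-[(3E,5E,7E,9E,11E,13E)-3,8,12-trimethyl-14-[(1R)-2,6,6-trimethylcyclohex-2-en-1-yl]tetradeca-1,3,5,7,9,11,13-heptaen-1-yl]-1,3-dioxolane, 1E/1Z mixture | CC1=CCCC(C)(C)[C@H]1/C=C/C(C)=C/C=C/C(C)=C/C=C/C=C(C)/C=CC1OCCO1 | intermediate (not isolated)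
22 | (6R)-10'-apo-ε-caroten-10'-al, (2E,4E,6E,8E,10E,12E,14E)-4,9,13-trimethyl-15-[(1R)-2,6,6-trimethylcyclohex-2-en-1-yl]pentadeca-2,4,6,8,10,12,14-heptaenal | CC1=CCCC(C)(C)[C@H]1/C=C/C(C)=C/C=C/C(C)=C/C=C/C=C(C)/C=C/C=O | intermediate
23 | 2-(triphenylphosphoranylidene)propanal | CC(C=O)=P(c1ccccc1)(c1ccccc1)c1ccccc1 | starting material
24 | (6R)-8'-apo-ε-caroten-8'-al, (2E,4E,6E,8E,10E,12E,14E,16E)-2,6,11,15-tetramethyl-17-[(1R)-2,6,6-trimethylcyclohex-2-en-1-yl]heptadeca-2,4,6,8,10,12,14,16-octaenal | CC1=CCCC(C)(C)[C@H]1/C=C/C(C)=C/C=C/C(C)=C/C=C/C=C(C)/C=C/C=C(C)/C=O | intermediate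
25 | tributyl{(2E)-5-[(2S)-3,3-dimethyloxiran-2-yl]-3-methylpent-2-en-1-ylidene}-λ5-phosphane | CCCCP(CCCC)(CCCC)=C/C=C(\C)CC[C@@H]1OC1(C)C | intermediate (not isolated)
26 | (6R,2'S)-1',2'-epoxy-1',2'-dihydro-ε,ψ-carotene, all-E | CC1=CCCC(C)(C)[C@H]1/C=C/C(C)=C/C=C/C(C)=C/C=C/C=C(C)/C=C/C=C(C)/C=C/C=C(\C)CC[C@@H]1OC1(C)C | target

**Step count and risks**

Total steps: 13. Longest linear sequence: 7 steps (1 → 2 → 4 → 5 → 8 → 9 → 12 → 26; steps 1, 2, 3, 5, 6, 7, 13).

The three steps most likely to fail: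

Step 5 (the proposed new coupling). Possible failures are hydro-detriflation of 7, homocoupling, or erosion of the E geometry at the alkenylnickel stage. The fallback uses known chemistry and sets out from 5: zinc insertion (Zn dust, LiCl, THF, 40 °C) gives {2-[(2S)-3,3-dimethyloxiran-2-yl]ethyl}zinc iodide F1, which is cross-coupled with 7 in a Negishi reaction (PdCl2(dppf), THF, 23 → 50 °C; oxidative addition of zerovalent palladium to the enol triflate and reductive elimination both proceed with retention). This comes back to the route at 8.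

Step 2. The tosylate in 2 sits α to a carbonyl, so partial epimerisation or halide displacement before the Grignard addition would lower the enantiomeric purity of the oxirane. The fallback sets out from 1 and never has a sulfonate next to a carbonyl. Excess MeMgBr (THF, 0 → 40 °C) gives (3R)-4-methylpentane-1,3,4-triol F2. TBSCl/imidazole silylates only the primary hydroxyl to give (3R)-1-[(tert-butyldimethylsilyl)oxy]-4-methylpentane-3,4-diol F3. MsCl/pyridine sulfonylates the secondary hydroxyl to give (3R)-1-[(tert-butyldimethylsilyl)oxy]-4-hydroxy-4-methylpentan-3-yl methanesulfonate F4. K2CO3/MeOH closes the oxirane with inversion to tert-butyl{2-[(2S)-3,3-dimethyloxiran-2-yl]ethoxy}dimethylsilane F5, and nBu4NF in THF removes the silyl group. This comes back to the route at 4.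

Step 13. The allylic ylide may give an inseparable 7'E/7'Z mixture or scramble the 5'E alkene. The fallback sets out from 9 and replaces the Wittig reaction by a Horner–Wittig sequence. The bromide 11 (made as in step 7) undergoes a Michaelis–Arbuzov reaction with ethyl diphenylphosphinite (toluene, 60 °C) to give {(2E)-5-[(2S)-3,3-dimethyloxiran-2-yl]-3-methylpent-2-en-1-yl}(diphenyl)phosphine oxide F6. Lithiation (nBuLi, THF, −78 °C) and addition to 24 gives the β-hydroxy phosphine oxide adduct F7. KH in THF then induces syn-elimination of diphenylphosphinate, which for allylic diphenylphosphine oxides is E-selective. This comes back to the route at 26.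

**Further compounds**

F1 | step 5 | {2-[(2S)-3,3-dimethyloxiran-2-yl]ethyl}zinc iodide | I[Zn]CC[C@@H]1OC1(C)C
F2 | step 2 | (3R)-4-methylpentane-1,3,4-triol | OCC[C@H](C(C)(C)O)O
F3 | step 2 | (3R)-1-[(tert-butyldimethylsilyl)oxy]-4-methylpentane-3,4-diol | CC(C)(C)[Si](C)(C)OCC[C@H](C(C)(C)O)O
F4 | step 2 | (3R)-1-[(tert-butyldimethylsilyl)oxy]-4-hydroxy-4-methylpentan-3-yl methanesulfonate | CC(C)(C)[Si](C)(C)OCC[C@H](C(C)(C)O)OS(C)(=O)=O
F5 | step 2 | tert-butyl{2-[(2S)-3,3-dimethyloxiran-2-yl]ethoxy}dimethylsilane | CC(C)(C)[Si](C)(C)OCC[C@@H]1OC1(C)C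
F6 | step 13 | {(2E)-5-[(2S)-3,3-dimethyloxiran-2-yl]-3-methylpent-2-en-1-yl}(diphenyl)phosphine oxide | O=P(C/C=C(\C)CC[C@@H]1OC1(C)C)(c1ccccc1)c1ccccc1
F7 | step 13 | β-hydroxy phosphine oxide adduct of lithiated F6 and 24 (diastereomer mixture at the two new sp3 carbons) | CC1=CCCC(C)(C)[C@H]1/C=C/C(C)=C/C=C/C(C)=C/C=C/C=C(C)/C=C/C=C(C)/C(O)C(/C=C(\C)CC[C@@H]1OC1(C)C)P(=O)(c1ccccc1)c1ccccc1
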